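## Structural features

- The target is a labdane-type diterpenoid diacid built on a decalin: ring A is C1–C5 plus C10, ring B is C5–C10. Labdane numbering is used throughout, and β means the face of the C10 methyl (C20).
- Assumption: read literally, the SMILES puts H-5 on the same face as the C10 methyl, so the decalin is cis-fused with (2S,4R,5S,9S,10R,13E) configuration; the route aims at exactly this isomer.
- Ring A carries a 2β-hydroxyl and a quaternary C4 (C19 methyl β, C18 carboxyl α); ring B carries the exocyclic methylene C8=C17 and, on C9, a chain C11–C16 ending in an (E)-3-methylacrylic acid (C13=C14, C15).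
- Four stereocentres are contiguous or 1,3-related (C4–C5–C10–C9), two of them quaternary and flanking C5; the fifth, C2, lies between two CH2 groups, β to both quaternary carbons.
- The β face holds both methyls, H-5, the C9 chain and the hydroxyl; the α face holds C18, C6 and C9. In the preferred chair of ring A the carboxyl and the C10–C9 bond are therefore syn-axial and the hydroxyl is equatorial.
- Fragile groups: the exocyclic alkene (migrates into the ring under acid), the E-enoic acid (geometry and position are labile at the ester-enolate stage), and the hindered axial acid, whose esters resist hydrolysis and which is best released directly as the acid.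
- The real difficulty is the cis ring fusion together with the relative configuration of the two quaternary centres and C9; polyene-cyclisation and annulation logic naturally give the trans-fused series.
- Feature exploited by the key step: the three α substituents on C4, C5 and C10 (C18, C6, C9) all converge on C8. One extra bond, C8–C18, turns rings A and B into a bicyclo[2.2.2]octane (bridgeheads C5 and C8) bridged by C1–C3, that is, a tricyclo[5.3.1.0(3,8)]undecane cage that one cycloaddition can build and in which connectivity alone dictates these stereocentres.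

## Logic of the disconnections

**21 ⇒ 20.** The bond C8–C18 is re-formed and C8=C17 becomes a C17–O single bond. The forward Grob-type cleavage releases the hindered acid as the free carboxylate and the acid-sensitive exocyclic alkene in the last operation, so neither is ever carried or deprotected. The gain is that the flexible cis-decalin becomes a rigid cage in which C4, C5, C9 and C10 cannot epimerise. The forward step demands hydroxide addition to a hindered, non-enolisable ketone and an anti-periplanar C18–C8/C17–O arrangement.

**20 ⇒ 16 (through 19, 18, 17).** No skeletal bond is cut. The C2 carbinol is traced to a ketone, the mesylate to a silyl ether, and C6–C7 to the alkene left by a cycloaddition. The reason is that the cage makes the 2β (equatorial) alcohol the thermodynamic epimer by a wide margin. The demand is a reduction under equilibrating conditions and a hydrogen transfer that spares the enoate.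

**16 ⇒ 15.** C5–C10 and C8–C9 are cut (retro-[4+2]). This removes rings A and B and four stereocentres (C5, C8, C9, C10) at once and leaves a monocyclic dienone with one quaternary stereocentre (C4) and an E alkene. The demand is a thermal intramolecular Diels–Alder reaction of an unactivated trisubstituted alkene, with a three-atom tether to fix regiochemistry and facial selectivity.

**15 ⇒ 11 (through 14).** The C5=C6 unsaturation and the C2 carbonyl are removed. The reason is that the dienone and the skipped enone are both too labile to carry through fragment union. The demand is a γ,δ-dehydrogenation that tolerates the skipped diene, and a neutral oxidation.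

**11 ⇒ 7 + 10.** C1–C2 is cut. The union is convergent, and 10 delivers C1, C9–C16, both E alkenes and the C15 ester in one piece from a commodity terpenoid ester. The demand is allylation through the primary (α) carbon with retention of the E geometry.

**10 ⇒ 8 (through 9).** The C1–Br bond is traced to a C–H bond of the terminal E methyl of 8; the demand is E-selective allylic oxidation remote from the ester.

**7 ⇒ 3 (through 6, 5, 4).** The aldehyde is traced to an allyl group (loss of one carbon), C17 to a one-carbon electrophile added at C8, and C7=C8 to a dehydrogenation. The demand is selective cleavage of the terminal alkene in the presence of the enone.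

**3 ⇒ 1 (through 2).** C3–C4 is cut. This is the only stereocentre that needs an external source of chirality; the demand is an enantioselective allylation that creates a quaternary α-carbon.

## Other disconnections considered

**Alternative 1:** (the first idea for a labdane) Cut C4–C5 and C9–C10 in a cation–olefin bicyclisation of the acyclic β-keto ester polyene A1, with a Z central alkene for the cis fusion and an allylsilane terminator for C8=C17. The ring fusion rests on concerted anti addition across the Z alkene; a tertiary cation at C10 is likely to live long enough to lose that memory and leak to the trans series. The initiator also places oxygen at C3, not C2, so a carbonyl transposition would follow, and four stereocentres would form without absolute control. The chosen cage fixes the same centres by connectivity.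

**Alternative 2:** Cut C1–C10 and C4–C5 by Robinson annulation, starting from the Wieland–Miescher ketone A2 and setting H-5 by hydrogenation. Oxygen again lands at C3, C4 must be doubly alkylated beside the ring fusion, and the C9 chain must be introduced at a neopentyl position. This means a long, protecting-group-heavy sequence in which every stereocentre is set separately. The chosen plan sets four in one step.

**Alternative 3:** Cut C3–C4 and C5–C10 in a type 1 intramolecular Diels–Alder reaction of the acyclic triene A3 (2-silyloxydiene plus Z α-methyl enoate), closing both rings directly.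
- The diene terminus C10 must carry an inside methyl, which slows the reaction and invites [1,5]-hydrogen shift.
- The tether forces the electronically mismatched orientation.
- To give the target's C9/C10 relationship, the C9 chain would have to eclipse that inside methyl (A(1,2) strain), so the existing stereocentre should steer towards the 9-epimer.

The cage route instead derives C9 from alkene geometry.

Key step: step 12

## Route

Step 1
Reactants: 1 2-methylcyclohexan-1-one
Product: 2 2-methyl-1-(trimethylsilyloxy)cyclohex-1-ene
Conditions: TMSCl, NaI, Et3N, MeCN, 25 °C; fractional distillation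
Reagents that add atoms: chlorotrimethylsilane, C[Si](C)(C)Cl
Why: Soft enolisation with iodotrimethylsilane formed in the flask under equilibrating conditions should favour the tetrasubstituted (thermodynamic) silyl enol ether, with the minor regioisomer removed by distillation; no stereocentre is present.

Step 2
Reactants: 2 2-methyl-1-(trimethylsilyloxy)cyclohex-1-ene
Product: 3 (2S)-2-methyl-2-(prop-2-en-1-yl)cyclohexan-1-one
Conditions: Pd2(dba)3 (2.5 mol%), (S)-t-BuPHOX (6 mol%), diallyl carbonate, tetrabutylammonium difluorotriphenylsilicate (35 mol%), THF, 25 °C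
Reagents that add atoms: diallyl carbonate, C=CCOC(=O)OCC=C
Why: Enantioselective Tsuji-type allylic alkylation: zerovalent palladium ionises the carbonate to a π-allyl complex, the released alkoxide/fluoride unmasks the enolate, and C–C bond formation within the ligand-bound palladium enolate sets the quaternary centre C4 as S, the sense known for this ligand and this enolate.

Step 3
Reactants: 3 (2S)-2-methyl-2-(prop-2-en-1-yl)cyclohexan-1-one
Product: 4 (6S)-6-methyl-6-(prop-2-en-1-yl)cyclohex-2-en-1-one
Conditions: IBX (1.5 equiv), DMSO/toluene, 70 °C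
Reagents that add atoms: none
Why: IBX-mediated α,β-dehydrogenation of a ketone; only the C8 side can enolise because C4 is quaternary, so a single enone should form and the stereocentre is untouched.

Step 4
Reactants: 4 (6S)-6-methyl-6-(prop-2-en-1-yl)cyclohex-2-en-1-one
Product: 5 (6S)-2-(hydroxymethyl)-6-methyl-6-(prop-2-en-1-yl)cyclohex-2-en-1-one
Conditions: aqueous HCHO (37%), DMAP (20 mol%), THF, 25 °C
Reagents that add atoms: formaldehyde, C=O
Why: Morita–Baylis–Hillman reaction: DMAP adds to C7, the resulting enolate attacks formaldehyde through C8, and elimination restores the enone; this installs C17 on C8.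

Step 5
Reactants: 5 (6S)-2-(hydroxymethyl)-6-methyl-6-(prop-2-en-1-yl)cyclohex-2-en-1-one
Product: 6 (6S)-2-{[(tert-butyldimethylsilyl)oxy]methyl}-6-methyl-6-(prop-2-en-1-yl)cyclohex-2-en-1-one
Conditions: TBSCl, imidazole, DMF, 25 °C
Reagents that add atoms: tert-butyldimethylsilyl chloride, CC(C)(C)[Si](C)(C)Cl
Why: Standard silylation of a primary allylic alcohol; the ether keeps C17–O inert until the fragmentation handle is needed.

Step 6
Reactants: 6 (6S)-2-{[(tert-butyldimethylsilyl)oxy]methyl}-6-methyl-6-(prop-2-en-1-yl)cyclohex-2-en-1-one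
Product: 7 2-[(1S)-3-{[(tert-butyldimethylsilyl)oxy]methyl}-1-methyl-2-oxocyclohex-3-en-1-yl]acetaldehyde
Conditions: OsO4 (2 mol%), NaIO4 (4 equiv), 2,6-lutidine, dioxane/H2O 3:1, 25 °C
Reagents that add atoms: osmium tetroxide (catalytic oxygen carrier), O=[Os](=O)(=O)=O; sodium periodate, [Na+].[O-][I](=O)(=O)=O
Why: Lemieux–Johnson cleavage: the electron-rich monosubstituted alkene is dihydroxylated far faster than the electron-poor trisubstituted enone, and periodate cleaves the diol so that the former internal allyl carbon becomes the C2 aldehyde.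

Step 7
Reactants: 8 methyl (2E)-3,7-dimethylocta-2,6-dienoate
Product: 9 methyl (2E,6E)-8-hydroxy-3,7-dimethylocta-2,6-dienoate
Conditions: SeO2 (0.5 equiv), t-BuOOH (3 equiv), CH2Cl2, 0 °C to 25 °C
Reagents that add atoms: tert-butyl hydroperoxide, CC(C)(C)OO; selenium dioxide (oxygen carrier), O=[Se]=O
Why: Selenium dioxide allylic oxidation (ene reaction then [2,3]-sigmatropic shift) selects the E methyl of the electron-rich terminal alkene and leaves the conjugated enoate alone.

Step 8
Reactants: 9 methyl (2E,6E)-8-hydroxy-3,7-dimethylocta-2,6-dienoate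
Product: 10 methyl (2E,6E)-8-bromo-3,7-dimethylocta-2,6-dienoate
Conditions: CBr4, PPh3, CH2Cl2, 0 °C
Reagents that add atoms: carbon tetrabromide, BrC(Br)(Br)Br
Why: Appel bromination of a primary allylic alcohol by SN2 displacement of the oxyphosphonium, without allylic transposition and with retention of both E alkenes.

Step 9
Reactants: 7 2-[(1S)-3-{[(tert-butyldimethylsilyl)oxy]methyl}-1-methyl-2-oxocyclohex-3-en-1-yl]acetaldehyde; 10 methyl (2E,6E)-8-bromo-3,7-dimethylocta-2,6-dienoate
Product: 11 methyl (2E,6E)-10-[(1S)-3-{[(tert-butyldimethylsilyl)oxy]methyl}-1-methyl-2-oxocyclohex-3-en-1-yl]-9-hydroxy-3,7-dimethyldeca-2,6-dienoate (both C9 epimers)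
Conditions: In powder (2 equiv), H2O (6 equiv), CH2Cl2, 25 °C, 48 h
Reagents that add atoms: none
Why: Indium-mediated Barbier allylation under water-poor, α-selective conditions: the branched γ-adduct formed first passes its allyl unit on by a 2-oxonia-Cope rearrangement to the linear α-adduct, a chair transition state with the C11 chain equatorial keeping the 6E alkene; the aldehyde reacts in preference to the hindered enone and the ester, and the new carbinol centre (C2) forms without control, which is immaterial because it is oxidised in step 11.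

Step 10
Reactants: 11 methyl (2E,6E)-10-[(1S)-3-{[(tert-butyldimethylsilyl)oxy]methyl}-1-methyl-2-oxocyclohex-3-en-1-yl]-9-hydroxy-3,7-dimethyldeca-2,6-dienoate
Product: 14 hydroxy dienone methyl (2E,6E)-10-[(1R)-3-{[(tert-butyldimethylsilyl)oxy]methyl}-1-methyl-2-oxocyclohexa-3,5-dien-1-yl]-9-hydroxy-3,7-dimethyldeca-2,6-dienoate, via bis-silylated dienol ether 12 (not isolated), via trimethylsilyl-ether dienone 13 (not isolated)
Conditions: TMSOTf (2.4 equiv), Et3N, CH2Cl2, −78 to 0 °C; then Pd(OAc)2 (1.1 equiv), MeCN, 25 °C; then citric acid, MeOH, 0 °C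
Reagents that add atoms: trimethylsilyl trifluoromethanesulfonate, C[Si](C)(C)OS(=O)(=O)C(F)(F)F (silyl groups of 12 and 13; none remains in 14)
Why: C4 is quaternary, so the O-silylated enone can lose only the γ-proton at C6 and gives the extended dienol ether (the carbinol is silylated in passing); Saegusa–Ito oxidation with divalent palladium then gives the linear dienone by β-hydride loss from C5, and mild methanolysis frees the C2 hydroxyl; no stereocentre is touched.

Step 11
Reactants: 14 hydroxy dienone (both C9 epimers)
Product: 15 methyl (2E,6E)-10-[(1R)-3-{[(tert-butyldimethylsilyl)oxy]methyl}-1-methyl-2-oxocyclohexa-3,5-dien-1-yl]-3,7-dimethyl-9-oxodeca-2,6-dienoate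
Conditions: Dess–Martin periodinane (1.3 equiv), CH2Cl2, 0 to 25 °C; rapid filtration through neutral alumina
Reagents that add atoms: none
Why: Dess–Martin oxidation under neutral conditions converts both carbinol epimers into the C2 ketone without moving the skipped C9=C10 alkene into conjugation; an sp2 C2 removes the stereochemical ambiguity before the cycloaddition.

Step 12
Reactants: 15 methyl (2E,6E)-10-[(1R)-3-{[(tert-butyldimethylsilyl)oxy]methyl}-1-methyl-2-oxocyclohexa-3,5-dien-1-yl]-3,7-dimethyl-9-oxodeca-2,6-dienoate
Product: 16 methyl (13E)-17-[(tert-butyldimethylsilyl)oxy]-2,18-dioxo-8α,18-cyclo-5β-labda-6,13-dien-15-oate (tricyclo[5.3.1.0(3,8)]undec-9-ene cage)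
Conditions: toluene (0.005 M), BHT (10 mol%), base-washed sealed tube, 150 °C
Reagents that add atoms: none
Why: This is a thermal intramolecular [4π+2π] Diels–Alder reaction of a cyclohexa-2,4-dienone with a tethered unactivated alkene, the reaction type by which 6-alkenyl-6-methylcyclohexa-2,4-dienones give patchoulane-type cages. The electron-poor diene C5=C6–C7=C8 adds suprafacially across the electron-rich C10=C9 alkene, forming C5–C10 and C8–C9 in one concerted, asynchronous event with no reagent. Ring B (C5–C10) is the new six-membered ring of the [4+2] addition, and ring A (C4, C3, C2, C1, C10, C5) closes at the same moment through the C5–C10 bond because the three-atom tether C3–C2–C1 links C4 to C10. Regiochemistry (C10 to C5, C9 to C8) is fixed by that tether, since three atoms cannot span the opposite orientation. For C5 and C10, the tether hangs from the stereogenic C4, so the alkene can reach only the diene face syn to C3, which puts H-5 and the C4 and C10 methyls on one face and C18, C6 and C9 on the other. For C9, suprafacial addition transfers the E geometry, so C11 ends cis to the C10 methyl (over the C6=C7 bridge) and H-9 cis to C1; C8 is a bridgehead and follows from the ring constraints. The step must outrun dienone dimerisation and migration of the β,γ-double bond: the C8 substituent and high dilution slow dimerisation, the sp2 C2 keeps ring A free of a syn-axial group in the transition state, and neutral base-free conditions preserve the skipped enone.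

Step 13
Reactants: 16 methyl (13E)-17-[(tert-butyldimethylsilyl)oxy]-2,18-dioxo-8α,18-cyclo-5β-labda-6,13-dien-15-oate
Product: 17 methyl (13E)-17-[(tert-butyldimethylsilyl)oxy]-2,18-dioxo-8α,18-cyclo-5β-labd-13-en-15-oate
Conditions: dipotassium azodicarboxylate, AcOH, MeOH/CH2Cl2, 25 °C
Reagents that add atoms: none
Why: Diimide delivers H2 in a concerted syn fashion to the strained cis-disubstituted C6=C7 bridge far faster than to the hindered trisubstituted enoate; C6 and C7 become CH2, so no stereocentre is created.

Step 14
Reactants: 17 methyl (13E)-17-[(tert-butyldimethylsilyl)oxy]-2,18-dioxo-8α,18-cyclo-5β-labd-13-en-15-oate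
Product: 18 methyl (13E)-17-hydroxy-2,18-dioxo-8α,18-cyclo-5β-labd-13-en-15-oate
Conditions: HF·pyridine, THF, 0 to 25 °C
Reagents that add atoms: none
Why: Fluoride cleavage of the primary silyl ether; buffered HF·pyridine avoids base at the enolisable C2 ketone, and retro-aldol loss of C17 is excluded because it would need a bridgehead enolate.

Step 15
Reactants: 18 methyl (13E)-17-hydroxy-2,18-dioxo-8α,18-cyclo-5β-labd-13-en-15-oate
Product: 19 methyl (13E)-17-(methanesulfonyloxy)-2,18-dioxo-8α,18-cyclo-5β-labd-13-en-15-oate
Conditions: MsCl, Et3N, CH2Cl2, −20 °C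
Reagents that add atoms: methanesulfonyl chloride, CS(=O)(=O)Cl
Why: Sulfonylation of the only hydroxyl; the neopentyl-type mesylate on the bridgehead CH2 can undergo neither SN2 nor E2 (no β-hydrogen) and is kept for the fragmentation.

Step 16
Reactants: 19 methyl (13E)-17-(methanesulfonyloxy)-2,18-dioxo-8α,18-cyclo-5β-labd-13-en-15-oate
Product: 20 methyl (13E)-2β-hydroxy-17-(methanesulfonyloxy)-18-oxo-8α,18-cyclo-5β-labd-13-en-15-oate
Conditions: Al(OiPr)3 (0.5 equiv), i-PrOH/toluene 1:4, 80 °C, acetone not removed
Reagents that add atoms: none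
Why: Meerwein–Ponndorf–Verley reduction, reversible through the Oppenauer reaction with the acetone formed, so the alcohol should settle at the thermodynamic equatorial 2β (2S) epimer; the axial 2α epimer would be syn-axial to the C4–C18 and C10–C9 bonds, and the C18 ketone between two quaternary carbons is too hindered for the six-membered hydride-transfer transition state.

Step 17
Reactants: 20 methyl (13E)-2β-hydroxy-17-(methanesulfonyloxy)-18-oxo-8α,18-cyclo-5β-labd-13-en-15-oate
Product: 21 (2S,4R,5S,9S,10R,13E)-2-hydroxylabda-8(17),13-diene-15,18-dioic acid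
Conditions: KOH (10 equiv), t-BuOH/H2O 4:1, 70 °C; then 1 M HCl to pH 2
Reagents that add atoms: potassium hydroxide, [K+].[OH-]
Why: Grob-type fragmentation of a β-(mesyloxymethyl) ketone: hydroxide adds to the strained, non-enolisable C18 ketone and the tetrahedral alkoxide expels mesylate through an anti-periplanar C18–C8/C17–O array, cutting C8–C18 to give the C18 carboxylate and the C8=C17 exocyclic alkene in one step; the methyl ester is saponified in the same pot and no stereocentre is touched, so the cis-decalin inherits C4, C5, C9 and C10 from the cage.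

## Compound list

1 | 2-methylcyclohexan-1-one (racemic) | CC1CCCCC1=O | starting material
2 | 2-methyl-1-(trimethylsilyloxy)cyclohex-1-ene | CC1=C(O[Si](C)(C)C)CCCC1 | intermediate
3 | (2S)-2-methyl-2-(prop-2-en-1-yl)cyclohexan-1-one | C=CC[C@]1(C)CCCCC1=O | intermediate
4 | (6S)-6-methyl-6-(prop-2-en-1-yl)cyclohex-2-en-1-one | C=CC[C@]1(C)CCC=CC1=O | intermediate
5 | (6S)-2-(hydroxymethyl)-6-methyl-6-(prop-2-en-1-yl)cyclohex-2-en-1-one | C=CC[C@]1(C)CCC=C(CO)C1=O | intermediate
6 | (6S)-2-{[(tert-butyldimethylsilyl)oxy]methyl}-6-methyl-6-(prop-2-en-1-yl)cyclohex-2-en-1-one | C=CC[C@]1(C)CCC=C(CO[Si](C)(C)C(C)(C)C)C1=O | intermediate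
7 | 2-[(1S)-3-{[(tert-butyldimethylsilyl)oxy]methyl}-1-methyl-2-oxocyclohex-3-en-1-yl]acetaldehyde | O=CC[C@]1(C)CCC=C(CO[Si](C)(C)C(C)(C)C)C1=O | intermediate
8 | methyl (2E)-3,7-dimethylocta-2,6-dienoate (methyl geranate) | COC(=O)/C=C(C)/CCC=C(C)C | starting material
9 | methyl (2E,6E)-8-hydroxy-3,7-dimethylocta-2,6-dienoate | COC(=O)/C=C(C)/CC/C=C(C)/CO | intermediate
10 | methyl (2E,6E)-8-bromo-3,7-dimethylocta-2,6-dienoate | COC(=O)/C=C(C)/CC/C=C(C)/CBr | intermediate
11 | methyl (2E,6E)-10-[(1S)-3-{[(tert-butyldimethylsilyl)oxy]methyl}-1-methyl-2-oxocyclohex-3-en-1-yl]-9-hydroxy-3,7-dimethyldeca-2,6-dienoate (both C9 epimers) | COC(=O)/C=C(C)/CC/C=C(C)/CC(O)C[C@]1(C)CCC=C(CO[Si](C)(C)C(C)(C)C)C1=O | intermediate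
12 | methyl (2E,6E)-10-[(1S)-3-{[(tert-butyldimethylsilyl)oxy]methyl}-1-methyl-2-(trimethylsilyloxy)cyclohexa-2,4-dien-1-yl]-3,7-dimethyl-9-(trimethylsilyloxy)deca-2,6-dienoate (not isolated) | COC(=O)/C=C(C)/CC/C=C(C)/CC(O[Si](C)(C)C)C[C@]1(C)CC=CC(CO[Si](C)(C)C(C)(C)C)=C1O[Si](C)(C)C | intermediate
13 | methyl (2E,6E)-10-[(1R)-3-{[(tert-butyldimethylsilyl)oxy]methyl}-1-methyl-2-oxocyclohexa-3,5-dien-1-yl]-3,7-dimethyl-9-(trimethylsilyloxy)deca-2,6-dienoate (not isolated) | COC(=O)/C=C(C)/CC/C=C(C)/CC(O[Si](C)(C)C)C[C@]1(C)C=CC=C(CO[Si](C)(C)C(C)(C)C)C1=O | intermediate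
14 | methyl (2E,6E)-10-[(1R)-3-{[(tert-butyldimethylsilyl)oxy]methyl}-1-methyl-2-oxocyclohexa-3,5-dien-1-yl]-9-hydroxy-3,7-dimethyldeca-2,6-dienoate (both C9 epimers) | COC(=O)/C=C(C)/CC/C=C(C)/CC(O)C[C@]1(C)C=CC=C(CO[Si](C)(C)C(C)(C)C)C1=O | intermediate
15 | methyl (2E,6E)-10-[(1R)-3-{[(tert-butyldimethylsilyl)oxy]methyl}-1-methyl-2-oxocyclohexa-3,5-dien-1-yl]-3,7-dimethyl-9-oxodeca-2,6-dienoate | COC(=O)/C=C(C)/CC/C=C(C)/CC(=O)C[C@]1(C)C=CC=C(CO[Si](C)(C)C(C)(C)C)C1=O | intermediate
16 | methyl (13E)-17-[(tert-butyldimethylsilyl)oxy]-2,18-dioxo-8α,18-cyclo-5β-labda-6,13-dien-15-oate (cage: C18 ketone bonded to C8 on the α face; H-5, C19 and C20 methyls β; C9 chain β, H-9 α) | CC(C)(C)[Si](C)(C)OC[C@@]13C=C[C@H]2[C@](C)(CC(=O)C[C@@]2(C)C3=O)[C@H]1CC/C(C)=C/C(=O)OC | intermediate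
17 | methyl (13E)-17-[(tert-butyldimethylsilyl)oxy]-2,18-dioxo-8α,18-cyclo-5β-labd-13-en-15-oate | CC(C)(C)[Si](C)(C)OC[C@@]13CC[C@H]2[C@](C)(CC(=O)C[C@@]2(C)C3=O)[C@H]1CC/C(C)=C/C(=O)OC | intermediate
18 | methyl (13E)-17-hydroxy-2,18-dioxo-8α,18-cyclo-5β-labd-13-en-15-oate | OC[C@@]13CC[C@H]2[C@](C)(CC(=O)C[C@@]2(C)C3=O)[C@H]1CC/C(C)=C/C(=O)OC | intermediate
19 | methyl (13E)-17-(methanesulfonyloxy)-2,18-dioxo-8α,18-cyclo-5β-labd-13-en-15-oate | CS(=O)(=O)OC[C@@]13CC[C@H]2[C@](C)(CC(=O)C[C@@]2(C)C3=O)[C@H]1CC/C(C)=C/C(=O)OC | intermediate
20 | methyl (13E)-2β-hydroxy-17-(methanesulfonyloxy)-18-oxo-8α,18-cyclo-5β-labd-13-en-15-oate | CS(=O)(=O)OC[C@@]13CC[C@H]2[C@](C)(C[C@H](O)C[C@@]2(C)C3=O)[C@H]1CC/C(C)=C/C(=O)OC | intermediate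
21 | (2S,4R,5S,9S,10R,13E)-2-hydroxylabda-8(17),13-diene-15,18-dioic acid, i.e. (1R,3S,4aR,5S,8aS)-5-[(3E)-4-carboxy-3-methylbut-3-en-1-yl]-3-hydroxy-1,4a-dimethyl-6-methylidenedecahydronaphthalene-1-carboxylic acid | C=C1CC[C@H]2[C@](C)(C[C@H](O)C[C@@]2(C)C(=O)O)[C@H]1CC/C(C)=C/C(=O)O | target

## Step count and least certain steps

Total: 17 steps. Longest linear sequence: 15 steps (steps 1–6 and 9–17); steps 7 and 8 prepare fragment 10.

**Step 12 (key step).** The most likely failure is slow cycloaddition of the unactivated trisubstituted alkene. Two competing processes could then take over: thermal migration of the skipped C9=C10 double bond into conjugation with the C2 ketone, which destroys the dienophile, and bimolecular Diels–Alder dimerisation of the dienone. The fallback moves the cycloaddition to the carbinol oxidation level, so that no enolisable β,γ-unsaturated ketone is present during the pericyclic step. It sets out from 14: heating 14 in dilute toluene should give the hydroxy cage methyl (13E)-17-[(tert-butyldimethylsilyl)oxy]-2-hydroxy-18-oxo-8α,18-cyclo-5β-labda-6,13-dien-15-oate F1 as a mixture of C2 epimers, the epimer with the syn-axial hydroxyl reacting through a twisted ring A. Dess–Martin oxidation of F1 then converges both epimers on 16, where the route is rejoined.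

**Step 9.** The likely problems are attack through the γ-carbon (C9), giving the branched isomer, and erosion of the 6E geometry during the allyl transfer. The fallback replaces the allyl-metal by a sulfone-stabilised carbanion, which can only react at C1. It sets out from 10 and 7.
- Displacement of 10 with PhSO2Na should give the allylic sulfone methyl (2E,6E)-3,7-dimethyl-8-(phenylsulfonyl)octa-2,6-dienoate F2.
- Deprotonation of F2 (LDA, −78 °C) and addition to 7 should give the β-hydroxy sulfone methyl (2E,6E)-10-[(1S)-3-{[(tert-butyldimethylsilyl)oxy]methyl}-1-methyl-2-oxocyclohex-3-en-1-yl]-9-hydroxy-3,7-dimethyl-8-(phenylsulfonyl)deca-2,6-dienoate F3.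
- Dess–Martin oxidation gives the β-keto sulfone, the 9-oxo analogue of F3, F4.
- SmI2 in THF/MeOH removes the sulfonyl group to give the diketone methyl (2E,6E)-10-[(1S)-3-{[(tert-butyldimethylsilyl)oxy]methyl}-1-methyl-2-oxocyclohex-3-en-1-yl]-3,7-dimethyl-9-oxodeca-2,6-dienoate F5.
- NaBH4 at −78 °C reduces the saturated ketone of F5 in preference to the hindered enone and returns to the route at 11.

**Step 10.** The likely problems are incomplete or regiochemically impure formation of the dienol ether, and palladium-induced isomerisation of the skipped diene during the stoichiometric oxidation. The fallback abandons the silyl enol ether/palladium sequence for a hypervalent-iodine dehydrogenation. It sets out from 11: excess IBX in DMSO at 70 °C should oxidise the C2 carbinol and dehydrogenate the enone at C5–C6 in one operation. The C2 ketone has no β-hydrogen and C4 is quaternary, so neither can react further. The fallback returns to the route at 15; no new compound is involved.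

**Step 16.** The likely problems are incomplete equilibration, leaving the kinetic axial 2α alcohol (hydride enters from the open β face); harmless exchange of the methyl ester with isopropanol; and slow attack at C18. The fallback replaces thermodynamic control by SN2 inversion. It sets out from 19.
- NaBH4 in MeOH at −20 °C should give the axial alcohol methyl (13E)-2α-hydroxy-17-(methanesulfonyloxy)-18-oxo-8α,18-cyclo-5β-labd-13-en-15-oate F6.
- Mitsunobu reaction (PPh3, DIAD, 4-nitrobenzoic acid), with the nucleophile entering from the unhindered β face, should give the inverted ester methyl (13E)-17-(methanesulfonyloxy)-2β-(4-nitrobenzoyloxy)-18-oxo-8α,18-cyclo-5β-labd-13-en-15-oate F7.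
- The conditions of step 17 applied to F7 cleave this ester as well, returning to the route at 21.

**Step 17.** The likely problem is slow addition of hydroxide to the ketone flanked by two quaternary carbons, which would let attack at sulfur (loss of the mesylate without fragmentation) compete. The fallback triggers the fragmentation from an internal alkoxide instead of an external nucleophile (Wharton-type). It sets out from 20.
- NaBH4 in MeOH/THF at 40 °C should reduce the C18 ketone to the carbinol methyl (13E)-2β,18-dihydroxy-17-(methanesulfonyloxy)-8α,18-cyclo-5β-labd-13-en-15-oate F8.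
- KOtBu in THF should then fragment F8 to the aldehyde methyl (13E)-2β-hydroxy-18-oxo-5β-labda-8(17),13-dien-15-oate F9.
- Pinnick oxidation (NaClO2, NaH2PO4, 2-methylbut-2-ene) gives the acid (13E)-2β-hydroxy-15-methoxy-15-oxo-5β-labda-8(17),13-dien-18-oic acid F10.
- LiOH in aqueous THF saponifies the side-chain ester, returning to the route at 21.

## Further compounds

F1 | step 12 | methyl (13E)-17-[(tert-butyldimethylsilyl)oxy]-2-hydroxy-18-oxo-8α,18-cyclo-5β-labda-6,13-dien-15-oate (C2 epimers) | CC(C)(C)[Si](C)(C)OC[C@@]13C=C[C@H]2[C@](C)(CC(O)C[C@@]2(C)C3=O)[C@H]1CC/C(C)=C/C(=O)OC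
F2 | step 9 | methyl (2E,6E)-3,7-dimethyl-8-(phenylsulfonyl)octa-2,6-dienoate | COC(=O)/C=C(C)/CC/C=C(C)/CS(=O)(=O)c1ccccc1
F3 | step 9 | methyl (2E,6E)-10-[(1S)-3-{[(tert-butyldimethylsilyl)oxy]methyl}-1-methyl-2-oxocyclohex-3-en-1-yl]-9-hydroxy-3,7-dimethyl-8-(phenylsulfonyl)deca-2,6-dienoate | COC(=O)/C=C(C)/CC/C=C(C)/C(C(O)C[C@]1(C)CCC=C(CO[Si](C)(C)C(C)(C)C)C1=O)S(=O)(=O)c1ccccc1
F4 | step 9 | methyl (2E,6E)-10-[(1S)-3-{[(tert-butyldimethylsilyl)oxy]methyl}-1-methyl-2-oxocyclohex-3-en-1-yl]-3,7-dimethyl-9-oxo-8-(phenylsulfonyl)deca-2,6-dienoate | COC(=O)/C=C(C)/CC/C=C(C)/C(C(=O)C[C@]1(C)CCC=C(CO[Si](C)(C)C(C)(C)C)C1=O)S(=O)(=O)c1ccccc1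
F5 | step 9 | methyl (2E,6E)-10-[(1S)-3-{[(tert-butyldimethylsilyl)oxy]methyl}-1-methyl-2-oxocyclohex-3-en-1-yl]-3,7-dimethyl-9-oxodeca-2,6-dienoate | COC(=O)/C=C(C)/CC/C=C(C)/CC(=O)C[C@]1(C)CCC=C(CO[Si](C)(C)C(C)(C)C)C1=O
F0 | step 10 | none | none
F6 | step 16 | methyl (13E)-2α-hydroxy-17-(methanesulfonyloxy)-18-oxo-8α,18-cyclo-5β-labd-13-en-15-oate | CS(=O)(=O)OC[C@@]13CC[C@H]2[C@](C)(C[C@@H](O)C[C@@]2(C)C3=O)[C@H]1CC/C(C)=C/C(=O)OC
F7 | step 16 | methyl (13E)-17-(methanesulfonyloxy)-2β-(4-nitrobenzoyloxy)-18-oxo-8α,18-cyclo-5β-labd-13-en-15-oate | CS(=O)(=O)OC[C@@]13CC[C@H]2[C@](C)(C[C@H](OC(=O)c4ccc(cc4)[N+](=O)[O-])C[C@@]2(C)C3=O)[C@H]1CC/C(C)=C/C(=O)OC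
F8 | step 17 | methyl (13E)-2β,18-dihydroxy-17-(methanesulfonyloxy)-8α,18-cyclo-5β-labd-13-en-15-oate (either C18 epimer) | CS(=O)(=O)OC[C@@]13CC[C@H]2[C@](C)(C[C@H](O)C[C@@]2(C)C3O)[C@H]1CC/C(C)=C/C(=O)OC
F9 | step 17 | methyl (13E)-2β-hydroxy-18-oxo-5β-labda-8(17),13-dien-15-oate | C=C1CC[C@H]2[C@](C)(C[C@H](O)C[C@@]2(C)C=O)[C@H]1CC/C(C)=C/C(=O)OC
F10 | step 17 | (13E)-2β-hydroxy-15-methoxy-15-oxo-5β-labda-8(17),13-dien-18-oic acid | C=C1CC[C@H]2[C@](C)(C[C@H](O)C[C@@]2(C)C(=O)O)[C@H]1CC/C(C)=C/C(=O)OC
A1 | alternative 1 | dimethyl (6Z,10Z,14E)-2,6,14-trimethyl-3-oxo-10-[(trimethylsilyl)methyl]hexadeca-6,10,14-trienedioate | COC(=O)C(C)C(=O)CC/C(C)=C\CC/C(C[Si](C)(C)C)=C/CC/C(C)=C/C(=O)OC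
A2 | alternative 2 | (8aS)-8a-methyl-3,4,8,8a-tetrahydronaphthalene-1,6(2H,7H)-dione (Wieland–Miescher ketone) | C[C@]12CCC(=O)C=C1CCCC2=O
A3 | alternative 3 | methyl (2Z,7S,8E)-10-[(tert-butyldimethylsilyl)oxy]-7-[(3E)-5-methoxy-3-methyl-5-oxopent-3-en-1-yl]-2,8-dimethyl-6-methylideneundeca-2,8,10-trienoate | C=C(O[Si](C)(C)C(C)(C)C)/C=C(C)/[C@@H](CC/C(C)=C/C(=O)OC)C(=C)CC/C=C(C)\C(=O)OC
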